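**Plan**

- Retrosynthesis: the C8 and C9 acyloxy groups go back to a ring C8=C9 olefin, which is cut by ring-closing metathesis. The lactone is cut at C6–C7 (carbonyl allylation) and at O–C12, the epoxide goes back to a C4=C5 olefin, and C1=C10 and C9–C10 are cut by Wittig and Stille reactions back to neryl acetate.
- Enabling feature: in the ten-membered carbocycle the threo C8/C9 diacyloxy pair lies next to the C1=C10 acrylate. C8=C9 is therefore the cis ring olefin of a 2-vinylacrylate, and the cis-fused C6–C7 γ-lactone and the cis C4–C5 epoxide fold the chain so that the two vinyl groups meet.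
- Forward order: open chain from neryl acetate, then the γ-lactone, then the ten-membered ring by metathesis, then the 8,9-epoxide, its opening by acetate and the C8 ester.
- Stereochemistry: C6/C7 from a ligand-controlled syn carbonyl allylation. C4/C5 from a hydroxyl-directed epoxidation governed by 1,3-allylic strain. C8/C9 by anti functionalisation of the ring olefin that begins on the face away from the lactone. The glycidate comes from the chiral pool.

Key step: step 12

Assumption: positions follow germacranolide numbering (C1=C10 enoate bearing the C14 ester, C4–C5 epoxide with the C15 methyl, lactone oxygen on C6, C11=C13 methylene, C12 lactone carbonyl); neryl acetate and methyl (S)-2-methylglycidate are taken as purchasable.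

**Route**

Step 1
Reactants: 1 acrolein; 2 methyl acrylate
Product: 3 methyl 3-hydroxy-2-methylidenepent-4-enoate (racemic)
Conditions: DABCO (15 mol %), excess 2 as solvent, rt
Reagents that add atoms: none
Why: Morita–Baylis–Hillman reaction, in which the ammonium enolate of 2 adds 1,2 to the aldehyde of 1 and loss of the amine restores the acrylate; the carbinol centre is erased in step 2, so it needs no control.

Step 2
Reactants: 3 methyl 3-hydroxy-2-methylidenepent-4-enoate
Product: 4 methyl (2Z)-2-(bromomethyl)penta-2,4-dienoate
Conditions: PBr3, Et2O, −10 to 0 °C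
Reagents that add atoms: phosphorus tribromide, BrP(Br)Br
Why: SN2′ bromination of a Baylis–Hillman alcohol with allylic transposition into the conjugated dienoate, whose favoured geometry has the vinyl group trans to the ester; a regioisomeric pentadienyl bromide would give the same allylmetal in step 9.

Step 3
Reactants: 5 neryl acetate, (2Z)-3,7-dimethylocta-2,6-dien-1-yl acetate
Product: 6 (2Z)-5-(3,3-dimethyloxiran-2-yl)-3-methylpent-2-en-1-yl acetate (racemic at the epoxide)
Conditions: mCPBA (1.0 equiv), NaHCO3, CH2Cl2, 0 °C
Reagents that add atoms: 3-chloroperbenzoic acid, OOC(=O)c1cccc(Cl)c1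
Why: Prilezhaev epoxidation, selective for the electron-rich terminal trisubstituted olefin over the 2,3-olefin deactivated by the allylic acetate; the epoxide configuration is irrelevant because the ring is cleaved next.

Step 4
Reactants: 6 (2Z)-5-(3,3-dimethyloxiran-2-yl)-3-methylpent-2-en-1-yl acetate
Product: 7 (2Z)-3-methyl-6-oxohex-2-en-1-yl acetate
Conditions: H5IO6, THF/Et2O, 0 °C
Reagents that add atoms: none
Why: Periodic acid hydrates the epoxide and cleaves the resulting glycol (Malaprade cleavage) to the C1 aldehyde and acetone without touching the Z allylic acetate.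

Step 5
Reactants: 7 (2Z)-3-methyl-6-oxohex-2-en-1-yl acetate
Product: 8 methyl (2Z,6Z)-8-acetoxy-2-iodo-6-methylocta-2,6-dienoate
Conditions: Ph3P=CHCO2Me, N-iodosuccinimide, MeCN, −20 °C; then 7, −20 °C to rt
Reagents that add atoms: methyl (triphenylphosphoranylidene)acetate, COC(=O)C=P(c1ccccc1)(c1ccccc1)c1ccccc1; N-iodosuccinimide, O=C1CCC(=O)N1I
Why: Wittig olefination with the α-iodo ylide formed in the flask; as a stabilised ylide it should place the ester trans to the chain, giving the (Z)-α-iodoenoate, and a minor E isomer would be removed by chromatography.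

Step 6
Reactants: 8 methyl (2Z,6Z)-8-acetoxy-2-iodo-6-methylocta-2,6-dienoate
Product: 9 methyl (2Z,6Z)-8-hydroxy-2-iodo-6-methylocta-2,6-dienoate
Conditions: K2CO3 (0.2 equiv), MeOH, 0 °C
Reagents that add atoms: none
Why: Base-catalysed transesterification removes the acetate while the methyl ester exchanges degenerately with methanol; it is done before the palladium step so that no allylic acetate can ionise there.

Step 7
Reactants: 9 methyl (2Z,6Z)-8-hydroxy-2-iodo-6-methylocta-2,6-dienoate; 10 tributyl(vinyl)stannane
Product: 11 methyl (2E,6Z)-2-ethenyl-8-hydroxy-6-methylocta-2,6-dienoate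
Conditions: Pd2(dba)3 (2.5 mol %), AsPh3 (10 mol %), CuI (10 mol %), NMP, rt to 40 °C
Reagents that add atoms: none
Why: Stille coupling; oxidative addition of zerovalent palladium into the vinyl C–I bond, transmetalation and reductive elimination occur with retention, so the new vinyl group stays cis to the chain (C9 cis to C2).

Step 8
Reactants: 11 methyl (2E,6Z)-2-ethenyl-8-hydroxy-6-methylocta-2,6-dienoate
Product: 12 methyl (2E,6Z)-2-ethenyl-6-methyl-8-oxoocta-2,6-dienoate
Conditions: activated MnO2 (excess), CH2Cl2, rt; used crude
Reagents that add atoms: none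
Why: Chemoselective oxidation of the allylic alcohol on the MnO2 surface, which should keep the Z enal geometry as in the nerol-to-neral oxidation.

Step 9
Reactants: 12 methyl (2E,6Z)-2-ethenyl-6-methyl-8-oxoocta-2,6-dienoate; 4 methyl (2Z)-2-(bromomethyl)penta-2,4-dienoate
Product: 14 dimethyl (2E,6Z,8S,9S)-2,9-diethenyl-8-hydroxy-6-methyl-10-methylideneundeca-2,6-dienedioate, via trimethylsilyl ether 13 (not isolated)
Conditions: CrCl2 (10 mol %), tridentate carbazole bis(oxazoline) ligand (11 mol %, the enantiomer that directs Re-face addition), i-Pr2NEt (20 mol %), Mn powder, Me3SiCl, THF, rt; then citric acid, MeOH, 0 °C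
Reagents that add atoms: none
Why: Catalytic asymmetric Nozaki–Hiyama–Kishi 2-(alkoxycarbonyl)allylation, in which the trivalent allylchromium species from 4 adds through its vinyl-bearing γ-carbon in a chair transition state with the vinyl group axial (syn C6/C7, as expected for 3-substituted 2-(bromomethyl)acrylates) while the ligand selects the Re face of the aldehyde, setting C6 and C7.

Step 10
Reactants: 14 dimethyl (2E,6Z,8S,9S)-2,9-diethenyl-8-hydroxy-6-methyl-10-methylideneundeca-2,6-dienedioate
Product: 15 methyl (2E)-2-ethenyl-6-{(2R,3S)-3-[(1R,2S)-1-hydroxy-2-(3-methoxy-3-oxoprop-1-en-2-yl)but-3-en-1-yl]-2-methyloxiran-2-yl}hex-2-enoate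
Conditions: mCPBA (1.05 equiv), NaHCO3, CH2Cl2, −20 to 0 °C
Reagents that add atoms: 3-chloroperbenzoic acid, OOC(=O)c1cccc(Cl)c1
Why: Hydroxyl-directed Prilezhaev epoxidation; 1,3-allylic strain with the chain cis on the Z trisubstituted olefin holds the carbinol hydrogen in the olefin plane, so the hydrogen-bonded peracid delivers oxygen to the hydroxyl face and should give the threo (4R,5S) epoxy alcohol, while the allylic-alcohol olefin reacts far faster than the vinyl and acrylate olefins.

Step 11
Reactants: 15 the (4R,5S,6R,7S) epoxy hydroxy diester
Product: 16 methyl (2E)-2-ethenyl-6-{(2R,3S)-2-methyl-3-[(2R,3S)-3-ethenyl-4-methylidene-5-oxooxolan-2-yl]oxiran-2-yl}hex-2-enoate (cis-β-vinyl-α-methylene lactone)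
Conditions: PPTS (0.2 equiv), 4 Å molecular sieves, toluene, 60 °C
Reagents that add atoms: none
Why: Acid-catalysed lactonisation of the γ-hydroxy acrylate (5-exo-trig acyl transfer) with retention at C6, so the syn adduct becomes the cis-fused lactone; the weak pyridinium acid should spare the trisubstituted epoxide.

Step 12
Reactants: 16 the cis-β-vinyl-α-methylene lactone bearing the 4,5-epoxide and the 2-vinyl enoate
Product: 17 methyl (1(10)E,4R,5S,6R,7S,8Z)-4,5-epoxygermacra-1(10),8,11(13)-trien-12,6-olid-14-oate
Conditions: second-generation Grubbs catalyst RuCl2(=CHPh)(PCy3)(H2IMes) (10 mol % in two portions), 1,4-benzoquinone (20 mol %), toluene (1 mM), 80 °C, argon sparge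
Reagents that add atoms: none
Why: The ruthenium benzylidene exchanges onto the monosubstituted C7 vinyl group, the new alkylidene undergoes [2+2] cycloaddition with the terminal vinyl of the 2-vinylacrylate, and cycloreversion releases ethylene and forms C8=C9. The closest known reaction type is diene–ene ring-closing metathesis to medium rings, which engages the terminal olefin of a conjugated diene and keeps the internal one. The ten-membered carbocycle is closed by macrocyclising metathesis between two chain ends held on the same side by the cis-fused lactone at C6–C7 and the cis epoxide at C4–C5, so that several ring torsions are already cisoid before closure. No stereocentre is formed; the ring size and the bicyclic constraint are expected to allow C8=C9 only as Z. The step needs site selectivity among five olefins, which should follow from substitution: the 1,1-disubstituted C11=C13 and the trisubstituted C1=C10 are electron-poor and hindered, and closure onto C1=C10 would give a more strained eight-membered ring. High dilution and removal of ethylene favour the ring over acyclic oligomers, and benzoquinone suppresses hydride-induced olefin migration at C7.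

Step 13
Reactants: 17 the ten-membered dienyl lactone
Product: 18 methyl (1(10)E,4R,5S,6R,7S,8R,9R)-8-bromo-4,5-epoxy-9-hydroxygermacra-1(10),11(13)-dien-12,6-olid-14-oate
Conditions: N-bromosuccinimide (1.1 equiv), THF/H2O (4:1), 0 °C, dark
Reagents that add atoms: N-bromosuccinimide, O=C1CCC(=O)N1Br; water, O
Why: Bromohydrin formation; Br+ should enter C8=C9 on the exposed face syn to H7 and away from the cis-fused lactone, the face a peracid or OsO4 would also choose and which would put the C8 oxygen on the wrong side, and water then opens the bromonium ion anti at the allylic carbon C9 (the regioisomeric bromohydrin would converge in step 14).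

Step 14
Reactants: 18 the 8-bromo-9-hydroxy lactone
Product: 19 methyl (1(10)E,4R,5S,6R,7R,8S,9R)-4,5:8,9-diepoxygermacra-1(10),11(13)-dien-12,6-olid-14-oate (8,9-epoxide on the lactone face)
Conditions: Ag2O, CH2Cl2, rt, dark
Reagents that add atoms: none
Why: Intramolecular Williamson closure (3-exo-tet) assisted by silver without a nucleophilic base; the C9 oxygen displaces bromide at C8 with inversion, which sets the C8–O bond cis to the lactone as in the target.

Step 15
Reactants: 19 the 4,5:8,9-diepoxide
Product: 20 methyl (1(10)E,4R,5S,6R,7R,8S,9S)-9-acetoxy-4,5-epoxy-8-hydroxygermacra-1(10),11(13)-dien-12,6-olid-14-oate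
Conditions: CsOAc (3 equiv), AcOH (3 equiv), DMF, 50 °C
Reagents that add atoms: acetic acid, CC(=O)O
Why: SN2 opening of the vinyl epoxide by acetate at the allylic carbon C9 from the exposed face with inversion, giving the threo 8-hydroxy-9-acetate with the C8–O bond untouched; the 4,5-epoxide, with a tertiary C4 and a hindered C5, should not react with a carboxylate.

Step 16
Reactants: 21 methyl (S)-2-methyloxirane-2-carboxylate
Product: 22 potassium (S)-2-methyloxirane-2-carboxylate
Conditions: KOH (1.0 equiv), MeOH, 0 °C to rt; evaporate to dryness
Reagents that add atoms: potassium hydroxide, [K+].[OH-]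
Why: Saponification of a glycidic ester to its stable salt; the quaternary stereocentre cannot epimerise and the acid-sensitive free glycidic acid is never handled.

Step 17
Reactants: 20 the 9-acetoxy-8-hydroxy lactone; 22 potassium (S)-2-methyloxirane-2-carboxylate
Product: 24 methyl (1(10)E,4R,5S,6R,7R,8S,9S)-9-acetoxy-4,5-epoxy-8-[(2S)-2-methyloxirane-2-carbonyloxy]germacra-1(10),11(13)-dien-12,6-olid-14-oate (the target), via mixed anhydride 23 (not isolated)
Conditions: 2,4,6-trichlorobenzoyl chloride, THF, rt; then 20, DMAP, toluene, rt
Reagents that add atoms: none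
Why: Yamaguchi esterification; DMAP transfers the less hindered glycidoyl group of the mixed anhydride to the secondary C8 hydroxyl with retention at C8 and at the glycidate centre, under conditions short and mild enough to limit acetyl migration from O9.

**Compound list**

1 | acrolein | C=CC=O | starting material
2 | methyl acrylate | C=CC(=O)OC | starting material
3 | methyl 3-hydroxy-2-methylidenepent-4-enoate (racemic) | C=CC(O)C(=C)C(=O)OC | intermediate
4 | methyl (2Z)-2-(bromomethyl)penta-2,4-dienoate | C=C/C=C(\CBr)C(=O)OC | intermediate
5 | neryl acetate | CC(C)=CCC/C(C)=C\COC(C)=O | starting material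
6 | (2Z)-5-(3,3-dimethyloxiran-2-yl)-3-methylpent-2-en-1-yl acetate | CC(=O)OC/C=C(C)\CCC1OC1(C)C | intermediate
7 | (2Z)-3-methyl-6-oxohex-2-en-1-yl acetate | CC(=O)OC/C=C(C)\CCC=O | intermediate
8 | methyl (2Z,6Z)-8-acetoxy-2-iodo-6-methylocta-2,6-dienoate | CC(=O)OC/C=C(C)\CC/C=C(\I)C(=O)OC | intermediate
9 | methyl (2Z,6Z)-8-hydroxy-2-iodo-6-methylocta-2,6-dienoate | OC/C=C(C)\CC/C=C(\I)C(=O)OC | intermediate
10 | tributyl(vinyl)stannane | C=C[Sn](CCCC)(CCCC)CCCC | starting material
11 | methyl (2E,6Z)-2-ethenyl-8-hydroxy-6-methylocta-2,6-dienoate | OC/C=C(C)\CC/C=C(\C=C)C(=O)OC | intermediate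
12 | methyl (2E,6Z)-2-ethenyl-6-methyl-8-oxoocta-2,6-dienoate | O=C/C=C(C)\CC/C=C(\C=C)C(=O)OC | intermediate
13 | trimethylsilyl ether of 14 | C=C(C(=O)OC)[C@H](C=C)[C@@H](O[Si](C)(C)C)/C=C(C)\CC/C=C(\C=C)C(=O)OC | intermediate
14 | dimethyl (2E,6Z,8S,9S)-2,9-diethenyl-8-hydroxy-6-methyl-10-methylideneundeca-2,6-dienedioate | C=C(C(=O)OC)[C@H](C=C)[C@@H](O)/C=C(C)\CC/C=C(\C=C)C(=O)OC | intermediate
15 | (4R,5S,6R,7S) epoxy hydroxy diester | C=C(C(=O)OC)[C@H](C=C)[C@@H](O)[C@@H]1O[C@]1(C)CC/C=C(\C=C)C(=O)OC | intermediate
16 | cis-β-vinyl-α-methylene lactone with 4,5-epoxide and 2-vinyl enoate (metathesis precursor) | C=C1C(=O)O[C@H]([C@H]1C=C)[C@@H]1O[C@]1(C)CC/C=C(\C=C)C(=O)OC | intermediate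
17 | methyl (1(10)E,4R,5S,6R,7S,8Z)-4,5-epoxygermacra-1(10),8,11(13)-trien-12,6-olid-14-oate (metathesis product) | C=C1C(=O)O[C@@H]2[C@H]1/C=C\C(C(=O)OC)=C/CC[C@@]1(C)O[C@@H]21 | intermediate
18 | (8R,9R)-8-bromo-9-hydroxy lactone | C=C1C(=O)O[C@@H]2[C@H]1[C@@H](Br)[C@H](O)/C(C(=O)OC)=C\CC[C@@]1(C)O[C@@H]21 | intermediate
19 | (8S,9R)-4,5:8,9-diepoxy lactone | C=C1C(=O)O[C@@H]2[C@H]1[C@@H]3O[C@@H]3/C(C(=O)OC)=C\CC[C@@]1(C)O[C@@H]21 | intermediate
20 | (8S,9S)-9-acetoxy-8-hydroxy lactone | C=C1C(=O)O[C@@H]2[C@H]1[C@H](O)[C@@H](OC(C)=O)/C(C(=O)OC)=C\CC[C@@]1(C)O[C@@H]21 | intermediate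
21 | methyl (S)-2-methyloxirane-2-carboxylate | COC(=O)[C@]1(C)CO1 | starting material
22 | potassium (S)-2-methyloxirane-2-carboxylate | [K+].[O-]C(=O)[C@]1(C)CO1 | intermediate
23 | (S)-2-methyloxirane-2-carboxylic 2,4,6-trichlorobenzoic anhydride | O=C(OC(=O)c1c(Cl)cc(Cl)cc1Cl)[C@]1(C)CO1 | intermediate
24 | CNP0274195.1 | C=C1C(=O)O[C@@H]2[C@H]1[C@H](OC(=O)[C@]1(C)CO1)[C@@H](OC(C)=O)/C(C(=O)OC)=C\CC[C@@]1(C)O[C@@H]21 | target

**Step count and risks**

Total: 17 steps. Longest linear sequence: 14 steps (steps 3–15 and 17, from neryl acetate); steps 1–2 and step 16 are side branches.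

Steps most likely to fail:

Step 12. Intermolecular metathesis may outrun closure of the strained bicyclic diene, or a ruthenium hydride may move the C8 olefin into conjugation before it reacts. The fallback inverts the order of the two ring formations. It sets out from 15, in which the chain is not yet tied into the lactone. Metathesis under the same dilution closes the ten-membered ring first and gives the monocyclic epoxy hydroxy diester F1. Its C6 hydroxyl is then lactonised onto the C12 ester with PPTS as in step 11, and the sequence rejoins the route at 17.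

Step 9. The chromium allylation may show low enantioselectivity or low syn selectivity, or the pentadienyl unit may bond through its terminal carbon. The fallback replaces the open organochromium addition by a closed, stereospecific allylboration. It sets out from 3, which is acetylated (Ac2O, DMAP) to methyl 3-acetoxy-2-methylidenepent-4-enoate F2. Copper-catalysed SN2′ borylation with bis(pinacolato)diboron (CuCl, KOAc, DMF) then gives methyl 2-[(pinacolatoboryl)methyl]penta-2,4-dienoate F3, with the vinyl group cis to the CH2B arm. Addition of F3 to enal 12 under a chiral BINOL-derived phosphoric acid passes through a chair transition state that turns the olefin geometry into the syn relationship and the catalyst chirality into the carbinol configuration. It rejoins the route at 14.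

Step 13. Facial discrimination of the ring olefin may be poor or reversed, with bromonium formation on the lactone face, so that step 14 would close the epoxide on the wrong side. The fallback applies if the olefin proves to accept electrophiles from the lactone face. It sets out from 17, which is treated with dimethyldioxirane in acetone at 0 °C. This concerted syn oxygen transfer would place the epoxide directly on that face and give 19, where the route is rejoined; no new compound is formed.

Further compounds

F1 | step 12 | dimethyl ten-membered epoxy hydroxy diester (C6-hydroxy, C12-methyl ester seco form of 17) | C=C(C(=O)OC)[C@@H]1/C=C\C(C(=O)OC)=C/CC[C@@]2(C)O[C@H]2[C@@H]1O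
F2 | step 9 | methyl 3-acetoxy-2-methylidenepent-4-enoate | C=CC(OC(C)=O)C(=C)C(=O)OC
F3 | step 9 | methyl (2E)-2-[(4,4,5,5-tetramethyl-1,3,2-dioxaborolan-2-yl)methyl]penta-2,4-dienoate | C=C/C=C(\CB1OC(C)(C)C(C)(C)O1)C(=O)OC
F0 | step 13 | none | none
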